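The numbers in the tables were generated by integration for an exercise.

Per molar of partner and per hour is the unit of the one number I carry through this flask.

common to all: substrate 0.050 M
- Sunday's: partner 0.090 M; the very flask that is asked about, followed so far
- Tuesday's: partner 0.18 M; run made earlier
- flask: partner 0.0900 M; time 12 h

| run | time / h | substrate / % | first product / % |
|---|---|---|---|
| Sunday's | 0.200 | 97.7 | 1.8 |
| Sunday's | 0.333 | 96.5 | 2.9 |
| Sunday's | 0.500 | 96.0 | 4.3 |
| Sunday's | 0.833 | 92.4 | 6.6 |
| Sunday's | 1.33 | 88.6 | 10.8 |
| Sunday's | 2.50 | 81.4 | 18.7 |
| Tuesday's | 0.500 | 91.7 | 8.5 |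
| Tuesday's | 1.50 | 77.6 | 22.6 |
| Tuesday's | 3.00 | 60.6 | 38.2 |
| Tuesday's | 5.00 | 44.8 | 53.4 |
| Tuesday's | 6.00 | 38.4 | 59.4 |
| Tuesday's | 8.00 | 28.5 | 68.7 |

(each reading ± 0.5 percentage points)

- a reading or a percentage of first product counts all its forms, free or not

* how much substrate there is at 12 h, in percent of the substrate charged
* how much first product there is at 12 h, in percent of the substrate charged
* how much bis adduct there is at 12 h, in percent of the substrate charged
* how much tris adduct there is at 12 h, in percent of the substrate charged

1. Tuesday's last reading gives 0.994 M⁻¹ h⁻¹ for the partner-corrected constant, the logarithm of the fraction of partner left over the fraction of substrate left, divided by the difference of the charges and by the time. Sunday's last reading, with half the partner, gives 0.967 M⁻¹ h⁻¹, so I take the step as first order in partner, within the scatter.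
2. First pass: I hold c_partner at its charge, a pseudo-first-order decay, and for Sunday's flask I get 34.2 % substrate at 12 h.
3. But that answer leaves c_partner at 0.0571 M. Going round with the straight mean of start and end gives 41.6 %.
4. Going round again gives 40.7 %, a move of 0.90 percentage points against 7.4 points on the round before.
5. The weak link is the straight mean, for c_partner does not fall in a straight line. So I solve the constant's own definition for substrate instead, and commit to 42.1 % substrate.
6. Tuesday's readings at 8.00 h leave 2.80 % beyond substrate and first product. I lend that figure to the two adducts here as a stand-in, which puts first product near 55.1 %.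

The forecast says 42.8 % substrate, 55.4 % first product, 1.75 % bis adduct and 0.05 % tris adduct, with “Tris adduct is negligible unless the third step is unexpectedly fast”.

The flask gives 42.2 % substrate, 55.9 % first product, 0.764 % bis adduct and 1.10 % tris adduct.

    substrate + partner → first product (k = 1.00 M⁻¹ h⁻¹)
    crystals ⇌ first product, rate k2*(cs2 - [first product]) while solid is left; crystals form when [first product] > cs2 (solubility = 1.20 mM, k = 25.0 h⁻¹)
    partner + first product → bis adduct (k = 0.850 M⁻¹ h⁻¹)
    partner + bis adduct → tris adduct (k = 2.50 M⁻¹ h⁻¹)

Of the first product in this flask at 12.0 h, 53.4 % of the substrate charged stands as crystals. Tris adduct stays at 1.10 % in this flask because first product dissolves only up to 1.2 mM and because of the time given: with that limit on dissolving taken away this flask holds 8.27 %, and left until 120 h it holds 9.49 %. With 0.15 M of partner the constant 0.994 M⁻¹ h⁻¹ gives 22.5 % substrate, and that neighbour flask holds 22.7 %.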